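**Retrosynthetic overview**
1. Target 22 ⇐ tribenzyl flavanone 21 (hydrogenolysis) ⇐ chromone 19 + arylboronic acid 20 by catalyst-controlled 1,4-arylation, which sets C2 and brings in ring B.
2. Chromone 19 ⇐ piperidine 14: ortho-lithiation/acetylation beside the MOM ether, MOM removal, enaminone closure of the pyranone ring C.
3. Piperidine 14 ⇐ N-methylpyridinium 13 by asymmetric hydrogenation (sets C2') ⇐ 2-arylpyridine 12.
4. Pyridine 12 ⇐ 5-aryl-1,2,4-triazine 8 + norbornadiene 9 (forms C3'–C4' and C5'–C6'); 8 ⇐ arylglyoxal 4 + formamidrazone; 4 ⇐ phloroacetophenone 1. The feature used is the C6–C2' bond from the ring A carbon lying between the C5 and C7 oxygens to the N-methylpiperidine, read as a reduced 2-arylpyridine whose N1', C2', C3' and C6' come from the triazine.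
5. Ring order: ring A (bought) → triazine → pyridine → piperidine → ring C; ring B arrives preformed.

Key step: step 5

Assumption: the ligand enantiomer named in step 11 is the one expected to give the S centre; if a first run shows the opposite sense, the mirror-image ligand is used. In step 7, a first run settles the choice of ligand enantiomer.

**Route**

Step 1
Reactants: 1 2',4',6'-trihydroxyacetophenone
Product: 2 1-[2,6-dihydroxy-4-(methoxymethoxy)phenyl]ethan-1-one
Conditions: MOMCl (1.05 equiv), i-Pr2NEt, THF/CH2Cl2, 0 °C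
Reagents that add atoms: chloromethyl methyl ether (MOMCl), COCCl
Why: The 4-OH is para to the acetyl group and not hydrogen-bonded to the carbonyl, so it is the most acidic and most accessible phenol and one equivalent of MOMCl should etherify it selectively (Williamson-type O-alkylation).

Step 2
Reactants: 2 1-[2,6-dihydroxy-4-(methoxymethoxy)phenyl]ethan-1-one
Product: 3 1-[2,6-bis(benzyloxy)-4-(methoxymethoxy)phenyl]ethan-1-one
Conditions: BnBr, K2CO3, DMF, 60 °C
Reagents that add atoms: benzyl bromide, BrCc1ccccc1
Why: Williamson etherification in warm DMF with carbonate breaks the carbonyl chelate of the two remaining ortho-phenols and benzylates both, while the MOM acetal is base-stable.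

Step 3
Reactants: 3 1-[2,6-bis(benzyloxy)-4-(methoxymethoxy)phenyl]ethan-1-one
Product: 4 2-[2,6-bis(benzyloxy)-4-(methoxymethoxy)phenyl]-2-oxoacetaldehyde (used crude)
Conditions: SeO2, 1,4-dioxane/H2O (20:1), 90 °C
Reagents that add atoms: selenium dioxide, O=[Se]=O
Why: Riley oxidation of an aryl methyl ketone to the arylglyoxal, a reaction that di-ortho-substituted aryl methyl ketones undergo, in a weakly acidic medium that should leave the MOM acetal and benzyl ethers intact.

Step 4
Reactants: 4 2-[2,6-bis(benzyloxy)-4-(methoxymethoxy)phenyl]-2-oxoacetaldehyde; 5 formamidine acetate; 6 hydrazine hydrate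
Product: 8 5-[2,6-bis(benzyloxy)-4-(methoxymethoxy)phenyl]-1,2,4-triazine, via formamidrazone 7 (not isolated)
Conditions: 5 + 6, MeOH, 0 °C, 30 min; then 4, 0 °C to rt
Reagents that add atoms: none
Why: Transamination of formamidine with hydrazine gives formamidrazone, whose hydrazine NH2 condenses with the aldehyde carbon and whose amidine nitrogen then closes onto the ketone, so the aryl group ends on C5 of the aromatic triazine (amidrazone–1,2-dicarbonyl condensation).

Step 5
Reactants: 8 5-[2,6-bis(benzyloxy)-4-(methoxymethoxy)phenyl]-1,2,4-triazine; 9 norbornadiene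
Product: 12 2-[2,6-bis(benzyloxy)-4-(methoxymethoxy)phenyl]pyridine, via bridged triazine–norbornadiene cycloadduct 10 (not isolated), via norbornene-fused dihydropyridine 11 (not isolated)
Conditions: 9 (10 equiv), 1,2-dichlorobenzene, 150 °C, sealed tube
Reagents that add atoms: none
Why: The electron-poor 2-azadiene C3=N4–C5=C6 of triazine 8 adds the strained norbornadiene double bond across C3 and C6 in an inverse-electron-demand Diels–Alder reaction to give adduct 10; cycloreversion expels N1=N2 as dinitrogen to give dihydropyridine 11, and a second retro-Diels–Alder reaction releases cyclopentadiene and aromatises the ring. The closest known reaction type is the 1,2,4-triazine-to-pyridine sequence with norbornadiene as an acetylene equivalent, which is established for aryl-1,2,4-triazines. The pyridine ring is closed by an intermolecular [4+2] cycloaddition that forms C3'–C4' (triazine C6 to one alkene carbon) and C5'–C6' (the other alkene carbon to triazine C3), with N4 becoming the ring nitrogen and C5 with its aryl group becoming C2'. No stereocentre survives, because the sp3 carbons of 10 and 11 are either expelled or aromatised. The step needs addition across C3/C6 and not across C5/N2, which is the normal mode for triazines with alkenes, and it needs no regiocontrol because the dienophile is symmetric and the aryl position is fixed by the triazine; excess norbornadiene suppresses twofold reaction. The di-ortho-substituted aryl ring is twisted out of the triazine plane, which limits its electron donation, so the azadiene should stay reactive enough at 150 °C, where MOM and benzyl ethers are stable.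

Step 6
Reactants: 12 2-[2,6-bis(benzyloxy)-4-(methoxymethoxy)phenyl]pyridine
Product: 13 2-[2,6-bis(benzyloxy)-4-(methoxymethoxy)phenyl]-1-methylpyridin-1-ium trifluoromethanesulfonate
Conditions: MeOTf (1.1 equiv), CH2Cl2, 0 °C to rt
Reagents that add atoms: methyl trifluoromethanesulfonate, COS(=O)(=O)C(F)(F)F
Why: N-alkylation (Menshutkin reaction) of the pyridine nitrogen, by far the best nucleophile present, with the small and powerful methyl triflate should overcome shielding by the twisted aryl group.

Step 7
Reactants: 13 2-[2,6-bis(benzyloxy)-4-(methoxymethoxy)phenyl]-1-methylpyridin-1-ium trifluoromethanesulfonate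
Product: 14 (2S)-2-[2,6-bis(benzyloxy)-4-(methoxymethoxy)phenyl]-1-methylpiperidine
Conditions: H2 (40 bar), [Ir(cod)Cl]2 (2 mol%), SynPhos (4.4 mol%), toluene/CH2Cl2 (1:1), 30 °C; then aq NaOH
Reagents that add atoms: none
Why: Iridium–bisphosphine asymmetric hydrogenation of a 2-aryl-N-alkylpyridinium salt, in which the chiral iridium hydride sets C2' when it reduces the cyclic 2-aryl iminium intermediate (ligand enantiomer chosen for S), while benzyl ethers and the MOM acetal are inert to this homogeneous catalyst.

Step 8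
Reactants: 14 (2S)-2-[2,6-bis(benzyloxy)-4-(methoxymethoxy)phenyl]-1-methylpiperidine
Product: 16 1-{2,4-bis(benzyloxy)-6-(methoxymethoxy)-3-[(2S)-1-methylpiperidin-2-yl]phenyl}ethan-1-one, via ortho-lithiated aryl 15 (not isolated)
Conditions: n-BuLi, THF, 0 °C; then MeC(O)N(OMe)Me, −78 °C to rt; H2O
Reagents that add atoms: N-methoxy-N-methylacetamide, CC(=O)N(C)OC
Why: Directed ortho-metalation lithiates the ring CH flanked by the MOM ether and a benzyloxy group (the two such positions are equivalent), and acylation with the N-methoxy-N-methylamide (Weinreb ketone synthesis) stops at the ketone, while the non-activated C2'–H is not deprotonated and the stereocentre is kept.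

Step 9
Reactants: 16 1-{2,4-bis(benzyloxy)-6-(methoxymethoxy)-3-[(2S)-1-methylpiperidin-2-yl]phenyl}ethan-1-one
Product: 17 1-{2,4-bis(benzyloxy)-6-hydroxy-3-[(2S)-1-methylpiperidin-2-yl]phenyl}ethan-1-one
Conditions: HCl (3 M in MeOH), 45 °C; then aq NaHCO3
Reagents that add atoms: none
Why: Acid-catalysed acetal exchange with methanol removes the MOM group, assisted by the neighbouring carbonyl, while the benzyl ethers and the protonated amine are stable.

Step 10
Reactants: 17 1-{2,4-bis(benzyloxy)-6-hydroxy-3-[(2S)-1-methylpiperidin-2-yl]phenyl}ethan-1-one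
Product: 19 5,7-bis(benzyloxy)-6-[(2S)-1-methylpiperidin-2-yl]-4H-chromen-4-one, via enaminone 18 (not isolated)
Conditions: Me2NCH(OMe)2, toluene, 100 °C; then conc. HCl, CH2Cl2, rt; aq NaHCO3
Reagents that add atoms: N,N-dimethylformamide dimethyl acetal, COC(OC)N(C)C
Why: Condensation of the methyl ketone with the amide acetal gives the enaminone, and acid then triggers intramolecular oxa-Michael addition of the phenol with loss of dimethylamine, closing ring C through the O1–C2 bond (enaminone route to chromones).

Step 11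
Reactants: 19 5,7-bis(benzyloxy)-6-[(2S)-1-methylpiperidin-2-yl]-4H-chromen-4-one; 20 [4-(benzyloxy)phenyl]boronic acid
Product: 21 (2S)-5,7-bis(benzyloxy)-2-[4-(benzyloxy)phenyl]-6-[(2S)-1-methylpiperidin-2-yl]-2,3-dihydro-4H-chromen-4-one
Conditions: Pd(OCOCF3)2 (10 mol%), (R)-t-BuPyOx (12 mol%), NH4PF6, CF3CO2H (1 equiv), H2O, ClCH2CH2Cl, 60 °C; then aq NaHCO3
Reagents that add atoms: none
Why: Asymmetric conjugate addition of an arylboronic acid to a chromone under divalent palladium/pyridine-oxazoline catalysis adds the aryl group across C2=C3 from the face set by the ligand, giving C2 as S under catalyst control because C2' is remote, with the amine kept protonated so that it does not bind palladium and with a mildly acidic medium that avoids ring-opening of the flavanone.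

Step 12
Reactants: 21 (2S)-5,7-bis(benzyloxy)-2-[4-(benzyloxy)phenyl]-6-[(2S)-1-methylpiperidin-2-yl]-2,3-dihydro-4H-chromen-4-one
Product: 22 (2S)-5,7-dihydroxy-2-(4-hydroxyphenyl)-6-[(2S)-1-methylpiperidin-2-yl]-2,3-dihydro-4H-chromen-4-one (CNP0146489.1)
Conditions: H2 (1 atm), 10% Pd/C, EtOAc/MeOH, rt
Reagents that add atoms: none
Why: Hydrogenolysis of the three aryl benzyl ethers over palladium on carbon at room temperature should be faster than cleavage of the hindered benzylic C2–O and C2'–N bonds, and the neutral conditions leave both stereocentres untouched.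

**Compound list**
1 | 2',4',6'-trihydroxyacetophenone | CC(=O)c1c(O)cc(O)cc1O | starting material
2 | 1-[2,6-dihydroxy-4-(methoxymethoxy)phenyl]ethan-1-one | COCOc1cc(O)c(C(C)=O)c(O)c1 | intermediate
3 | 1-[2,6-bis(benzyloxy)-4-(methoxymethoxy)phenyl]ethan-1-one | COCOc1cc(OCc2ccccc2)c(C(C)=O)c(OCc2ccccc2)c1 | intermediate
4 | 2-[2,6-bis(benzyloxy)-4-(methoxymethoxy)phenyl]-2-oxoacetaldehyde | COCOc1cc(OCc2ccccc2)c(C(=O)C=O)c(OCc2ccccc2)c1 | intermediate
5 | formamidine acetate | N=CN.CC(=O)O | starting material
6 | hydrazine hydrate | NN.O | starting material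
7 | formamidrazone (formimidic hydrazide, present as its acetate salt) | NC=NN | intermediate (not isolated)
8 | 5-[2,6-bis(benzyloxy)-4-(methoxymethoxy)phenyl]-1,2,4-triazine | COCOc1cc(OCc2ccccc2)c(-c2cnncn2)c(OCc2ccccc2)c1 | intermediate
9 | norbornadiene (bicyclo[2.2.1]hepta-2,5-diene) | C1=CC2C=CC1C2 | starting material
10 | bridged [4+2] adduct: triazine C3 and C6 bonded to the two carbons of one norbornadiene double bond, N1=N2 and N4=C5 as bridges (stereoisomer mixture) | COCOc1cc(OCc2ccccc2)c(C2=NC3N=NC2C2C4C=CC(C4)C32)c(OCc2ccccc2)c1 | intermediate (not isolated)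
11 | norbornene-fused 3,4-dihydropyridine formed from 10 by loss of N2 (stereoisomer mixture) | COCOc1cc(OCc2ccccc2)c(C2=CC3C4C=CC(C4)C3C=N2)c(OCc2ccccc2)c1 | intermediate (not isolated)
12 | 2-[2,6-bis(benzyloxy)-4-(methoxymethoxy)phenyl]pyridine | COCOc1cc(OCc2ccccc2)c(-c2ccccn2)c(OCc2ccccc2)c1 | intermediate
13 | 2-[2,6-bis(benzyloxy)-4-(methoxymethoxy)phenyl]-1-methylpyridin-1-ium trifluoromethanesulfonate | C[n+]1ccccc1-c1c(OCc2ccccc2)cc(OCOC)cc1OCc1ccccc1.[O-]S(=O)(=O)C(F)(F)F | intermediate
14 | (2S)-2-[2,6-bis(benzyloxy)-4-(methoxymethoxy)phenyl]-1-methylpiperidine | CN1CCCC[C@H]1c1c(OCc2ccccc2)cc(OCOC)cc1OCc1ccccc1 | intermediate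
15 | {2,4-bis(benzyloxy)-6-(methoxymethoxy)-3-[(2S)-1-methylpiperidin-2-yl]phenyl}lithium | CN1CCCC[C@H]1c1c(OCc2ccccc2)c([Li])c(OCOC)cc1OCc1ccccc1 | intermediate (not isolated)
16 | 1-{2,4-bis(benzyloxy)-6-(methoxymethoxy)-3-[(2S)-1-methylpiperidin-2-yl]phenyl}ethan-1-one | CN1CCCC[C@H]1c1c(OCc2ccccc2)c(C(C)=O)c(OCOC)cc1OCc1ccccc1 | intermediate
17 | 1-{2,4-bis(benzyloxy)-6-hydroxy-3-[(2S)-1-methylpiperidin-2-yl]phenyl}ethan-1-one | CN1CCCC[C@H]1c1c(OCc2ccccc2)c(C(C)=O)c(O)cc1OCc1ccccc1 | intermediate
18 | (E)-1-{2,4-bis(benzyloxy)-6-hydroxy-3-[(2S)-1-methylpiperidin-2-yl]phenyl}-3-(dimethylamino)prop-2-en-1-one | CN1CCCC[C@H]1c1c(OCc2ccccc2)c(C(=O)/C=C/N(C)C)c(O)cc1OCc1ccccc1 | intermediate (not isolated)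
19 | 5,7-bis(benzyloxy)-6-[(2S)-1-methylpiperidin-2-yl]-4H-chromen-4-one | CN1CCCC[C@H]1c1c(OCc2ccccc2)cc2occc(=O)c2c1OCc1ccccc1 | intermediate
20 | [4-(benzyloxy)phenyl]boronic acid | OB(O)c1ccc(OCc2ccccc2)cc1 | starting material
21 | (2S)-5,7-bis(benzyloxy)-2-[4-(benzyloxy)phenyl]-6-[(2S)-1-methylpiperidin-2-yl]-2,3-dihydro-4H-chromen-4-one | CN1CCCC[C@H]1c1c(OCc2ccccc2)cc2c(c1OCc1ccccc1)C(=O)C[C@@H](c1ccc(OCc3ccccc3)cc1)O2 | intermediate
22 | (2S)-5,7-dihydroxy-2-(4-hydroxyphenyl)-6-[(2S)-1-methylpiperidin-2-yl]-2,3-dihydro-4H-chromen-4-one | CN1CCCC[C@H]1c1c(O)cc2c(c1O)C(=O)C[C@@H](c1ccc(O)cc1)O2 | target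

**Step count**
Total steps: 12. Longest linear sequence: 12 steps (from 1).

**Steps most likely to fail**

Step 7. Hydride delivery to the hindered, di-ortho-substituted 2-aryl iminium intermediate may be slow or poorly face-selective, giving incomplete reduction or low enantiomeric purity. Fallback: starting from pyridinium salt 13, reduction with NaBH4 in MeOH at 0 °C should give the racemic 2-aryl-1-methyl-1,2,3,6-tetrahydropyridine F1. Hydrogenation of its isolated cis-alkene with RhCl(PPh3)3 and H2, which does not touch benzyl ethers, gives the racemic piperidine F2. Classical resolution by crystallisation with O,O'-di-p-toluoyltartaric acid gives the diastereomeric salt F3 (the acid enantiomer is selected so that this salt carries the S base), and liberation with aq NaOH returns to 14.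

Step 5. The non-activated triazine may cycloadd too slowly, so that thermal decomposition or reaction with liberated cyclopentadiene competes. Fallback: starting from glyoxal 4, condensation with ethyl oxalamidrazonate (ethyl 2-amino-2-hydrazinylideneacetate) gives the ester-activated triazine, ethyl 5-aryl-1,2,4-triazine-3-carboxylate F4. With norbornadiene 9 in refluxing toluene this lower-LUMO triazine gives ethyl 6-arylpyridine-2-carboxylate F5. Saponification with LiOH gives the picolinic acid F6, and protodecarboxylation (Ag2CO3, AcOH, DMSO, 120 °C) returns to pyridine 12.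

Step 11. The amine may inhibit the catalyst, the electron-rich 5-alkoxychromone may convert slowly while the electron-rich boronic acid protodeboronates, and facial selectivity may be poor. Fallback: starting from hydroxyacetophenone 17, Claisen–Schmidt condensation with 4-(benzyloxy)benzaldehyde (KOH, EtOH) gives the chalcone F7. Oxa-Michael cyclisation (NaOAc, EtOH, reflux) gives flavanone 21 together with its 2R epimer F8. Because C2' is fixed the two are diastereomers and are separated by chromatography; F8 is re-equilibrated through the chalcone under the same conditions, and the route rejoins at 21.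

**Further compounds**
F1 | step 7 | racemic 2-[2,6-bis(benzyloxy)-4-(methoxymethoxy)phenyl]-1-methyl-1,2,3,6-tetrahydropyridine | CN1CC=CCC1c1c(OCc2ccccc2)cc(OCOC)cc1OCc1ccccc1
F2 | step 7 | racemic 2-[2,6-bis(benzyloxy)-4-(methoxymethoxy)phenyl]-1-methylpiperidine | CN1CCCCC1c1c(OCc2ccccc2)cc(OCOC)cc1OCc1ccccc1
F3 | step 7 | salt of 14 with O,O'-di-p-toluoyltartaric acid (hand of the acid not drawn) | CN1CCCC[C@H]1c1c(OCc2ccccc2)cc(OCOC)cc1OCc1ccccc1.OC(=O)C(OC(=O)c1ccc(C)cc1)C(OC(=O)c1ccc(C)cc1)C(O)=O
F4 | step 5 | ethyl 5-[2,6-bis(benzyloxy)-4-(methoxymethoxy)phenyl]-1,2,4-triazine-3-carboxylate | CCOC(=O)c1nncc(n1)-c1c(OCc2ccccc2)cc(OCOC)cc1OCc1ccccc1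
F5 | step 5 | ethyl 6-[2,6-bis(benzyloxy)-4-(methoxymethoxy)phenyl]pyridine-2-carboxylate | CCOC(=O)c1cccc(n1)-c1c(OCc2ccccc2)cc(OCOC)cc1OCc1ccccc1
F6 | step 5 | 6-[2,6-bis(benzyloxy)-4-(methoxymethoxy)phenyl]pyridine-2-carboxylic acid | OC(=O)c1cccc(n1)-c1c(OCc2ccccc2)cc(OCOC)cc1OCc1ccccc1
F7 | step 11 | (E)-1-{2,4-bis(benzyloxy)-6-hydroxy-3-[(2S)-1-methylpiperidin-2-yl]phenyl}-3-[4-(benzyloxy)phenyl]prop-2-en-1-one | CN1CCCC[C@H]1c1c(OCc2ccccc2)c(C(=O)/C=C/c2ccc(OCc3ccccc3)cc2)c(O)cc1OCc1ccccc1
F8 | step 11 | (2R)-5,7-bis(benzyloxy)-2-[4-(benzyloxy)phenyl]-6-[(2S)-1-methylpiperidin-2-yl]-2,3-dihydro-4H-chromen-4-one | CN1CCCC[C@H]1c1c(OCc2ccccc2)cc2c(c1OCc1ccccc1)C(=O)C[C@H](c1ccc(OCc3ccccc3)cc1)O2
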